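**Plan**

- Ring numbering used throughout: C1 ketone, C2 methyl-bearing alkene carbon, C3 alkene carbon with the 2-oxopentyl arm, C4 methylene, C5 secondary carbinol, C6 quaternary carbon with methyl and the orsellinate. The enabling feature is the α-ketol C1(=O)–C6(O): two neighbouring ring carbons that are both carbonyl carbons in an open chain, so C1–C6 can be made by an acyl anion from a C1 enal adding to a C6 methyl ketone, which closes the only carbocycle.
- Retrosynthetic cuts, in order: the ester C–O bond at O6 (orsellinic acid); C1–C6 (ring opened to an acyclic enal methyl ketone); C3–C4 (alkenyllithium plus epoxide); C2–CH3 together with C3–I (carbomagnesiation/iodination of an alkynol); the bond from the dithiane carbon to its propargylic CH2.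
- Forward: the chain is joined linearly (dithiane alkylation, methylmagnesiation/iodination, epoxide opening, silylation, double oxidation). The cyclohexenone ring is then closed by the carbene-catalysed benzoin reaction, followed by esterification at O6, dithiane hydrolysis and desilylation.
- Stereochemistry: C5 (S) comes from the Sharpless kinetic-resolution epoxidation of but-3-en-2-ol with D-(−)-tartrate; the oxirane carbon becomes C5 and the carbinol carbon becomes the C6 ketone. C6 (R), hydroxyl trans to O5, is set in the ring closure by the C5 silyloxy group and the chiral triazolium together. The alkene geometry (C1 cis to C4) comes from the anti addition in the carbomagnesiation.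

Key step: step 13

Assumption: 4-chlorobut-2-yn-1-ol (the monochloride of but-2-yne-1,4-diol) is taken as a purchasable starting material.
Assumption: both antipodes of the aminoindanol triazolium salt are purchasable; the (5aR,10bS) salt is written in step 13 as the one expected to reinforce the substrate's bias toward the 5,6-trans ketol, and its mirror image would replace it if a trial run showed a mismatch.
Remark: the oxan-2-yl (THP) acetal carbons are stereorandom, so 13, 15 and 16 are mixtures of acetal epimers that converge in step 11.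

**Route**

Step 1
Reactants: 1 butanal
Product: 2 2-propyl-1,3-dithiane
Conditions: HS(CH2)3SH, BF3·OEt2 (cat.), CH2Cl2, 0 °C to rt
Reagents that add atoms: propane-1,3-dithiol, SCCCS
Why: Lewis-acid-catalysed dithioacetalisation of an unhindered aldehyde masks the future side-chain ketone carbon and makes it an acyl anion equivalent for the Corey–Seebach alkylation of step 3.

Step 2
Reactants: 3 4-chlorobut-2-yn-1-ol
Product: 4 2-[(4-chlorobut-2-yn-1-yl)oxy]oxane
Conditions: 3,4-dihydro-2H-pyran, pyridinium p-toluenesulfonate (cat.), CH2Cl2, rt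
Reagents that add atoms: 3,4-dihydro-2H-pyran, C1=COCCC1
Why: Acid-catalysed addition of the alcohol to the enol ether (tetrahydropyranylation) hides the hydroxyl from the organolithium of step 3 and leaves the propargylic chloride untouched.

Step 3
Reactants: 2 2-propyl-1,3-dithiane; 4 2-[(4-chlorobut-2-yn-1-yl)oxy]oxane
Product: 6 2-{[4-(2-propyl-1,3-dithian-2-yl)but-2-yn-1-yl]oxy}oxane, via 2-lithio-2-propyl-1,3-dithiane 5 (not isolated)
Conditions: n-BuLi, THF, −30 °C; then 4, −78 °C to rt
Reagents that add atoms: none
Why: Corey–Seebach alkylation, in which the sulfur-stabilised carbanion displaces the primary propargylic chloride by SN2 and sets the carbon that will be the side-chain ketone.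

Step 4
Reactants: 6 2-{[4-(2-propyl-1,3-dithian-2-yl)but-2-yn-1-yl]oxy}oxane
Product: 7 4-(2-propyl-1,3-dithian-2-yl)but-2-yn-1-ol
Conditions: TsOH·H2O (cat.), MeOH, rt
Reagents that add atoms: none
Why: Acid-catalysed acetal exchange with methanol frees the propargylic hydroxyl needed as directing group, and the dithiane is inert to protic acid.

Step 5
Reactants: 7 4-(2-propyl-1,3-dithian-2-yl)but-2-yn-1-ol
Product: 9 (2Z)-3-iodo-2-methyl-4-(2-propyl-1,3-dithian-2-yl)but-2-en-1-ol, via alkenylmagnesium chelate 8 (not isolated)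
Conditions: MeMgBr (4 equiv), CuI (20 mol%), THF, 0 °C then reflux; then I2, −78 °C to 0 °C
Reagents that add atoms: methylmagnesium bromide, C[Mg]Br; iodine, II
Why: Copper-catalysed, alkoxide-directed anti-carbomagnesiation of a propargylic alcohol puts methyl on the proximal carbon (C2) and magnesium on C3 in a five-membered chelate, and iodinolysis with retention gives the iodide with I cis to CH2OH, which fixes the later C1/C4 cis relationship.

Step 6
Reactants: 9 (2Z)-3-iodo-2-methyl-4-(2-propyl-1,3-dithian-2-yl)but-2-en-1-ol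
Product: 10 2-{[(2Z)-3-iodo-2-methyl-4-(2-propyl-1,3-dithian-2-yl)but-2-en-1-yl]oxy}oxane
Conditions: 3,4-dihydro-2H-pyran, pyridinium p-toluenesulfonate (cat.), CH2Cl2, rt
Reagents that add atoms: 3,4-dihydro-2H-pyran, C1=COCCC1
Why: Tetrahydropyranylation gives an acetal that tolerates tert-butyllithium and, unlike a silyl ether cis to the alkenyllithium, cannot undergo oxygen-to-carbon silyl migration.

Step 7
Reactants: 11 racemic but-3-en-2-ol
Product: 12 (2R,3S)-3,4-epoxybutan-2-ol
Conditions: Ti(OiPr)4 (0.2 equiv), D-(−)-diisopropyl tartrate (0.3 equiv), t-BuOOH (0.45 equiv), 4 Å molecular sieves, CH2Cl2, −20 °C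
Reagents that add atoms: tert-butyl hydroperoxide, CC(C)(C)OO
Why: Sharpless kinetic resolution, in which the D-(−)-tartrate catalyst epoxidises the (R)-alcohol fast and on the face that gives the erythro epoxy alcohol, so the oxirane carbon (the later C5) is S, while the carbinol configuration is of no consequence because that carbon becomes the C6 ketone.

Step 8
Reactants: 12 (2R,3S)-3,4-epoxybutan-2-ol
Product: 13 2-{(1R)-1-[(2S)-oxiran-2-yl]ethoxy}oxane
Conditions: 3,4-dihydro-2H-pyran, pyridinium p-toluenesulfonate (cat.), CH2Cl2, 0 °C to rt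
Reagents that add atoms: 3,4-dihydro-2H-pyran, C1=COCCC1
Why: Tetrahydropyranylation under a buffered acid catalyst leaves the epoxide intact and gives an ether that cannot migrate to the alkoxide formed next to it in step 9.

Step 9
Reactants: 10 2-{[(2Z)-3-iodo-2-methyl-4-(2-propyl-1,3-dithian-2-yl)but-2-en-1-yl]oxy}oxane; 13 2-{(1R)-1-[(2S)-oxiran-2-yl]ethoxy}oxane
Product: 15 (2E,5S,6R)-2-methyl-1,6-bis(oxan-2-yloxy)-3-[(2-propyl-1,3-dithian-2-yl)methyl]hept-2-en-5-ol, via alkenyllithium 14 (not isolated)
Conditions: t-BuLi (2.1 equiv), Et2O, −78 °C; then 13, BF3·OEt2, −78 °C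
Reagents that add atoms: none
Why: Iodine–lithium exchange proceeds with retention of alkene geometry and the alkenyllithium opens the BF3-activated monosubstituted epoxide by SN2 at its terminal CH2, which forms C3–C4 and leaves the oxirane stereocentre as the C5 (S) carbinol.

Step 10
Reactants: 15 (2E,5S,6R)-2-methyl-1,6-bis(oxan-2-yloxy)-3-[(2-propyl-1,3-dithian-2-yl)methyl]hept-2-en-5-ol
Product: 16 the C5 tert-butyldimethylsilyl ether of 15
Conditions: TBSCl, imidazole, 4-(dimethylamino)pyridine (cat.), DMF, 40 °C
Reagents that add atoms: tert-butyldimethylsilyl chloride, CC(C)(C)[Si](C)(C)Cl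
Why: Imidazole-promoted silylation of the only free hydroxyl places on O5 the group that must stay through ring closure and esterification, under conditions that do not touch the acetals.

Step 11
Reactants: 16 the C5 tert-butyldimethylsilyl ether of 15
Product: 17 (2E,5S,6R)-5-[(tert-butyldimethylsilyl)oxy]-2-methyl-3-[(2-propyl-1,3-dithian-2-yl)methyl]hept-2-ene-1,6-diol
Conditions: pyridinium p-toluenesulfonate, MeOH, 40 °C
Reagents that add atoms: none
Why: Mild acid-catalysed transacetalisation to methanol removes both THP groups at once, a selectivity over a secondary tert-butyldimethylsilyl ether that is routine.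

Step 12
Reactants: 17 (2E,5S,6R)-5-[(tert-butyldimethylsilyl)oxy]-2-methyl-3-[(2-propyl-1,3-dithian-2-yl)methyl]hept-2-ene-1,6-diol
Product: 18 (2E,5S)-5-[(tert-butyldimethylsilyl)oxy]-2-methyl-6-oxo-3-[(2-propyl-1,3-dithian-2-yl)methyl]hept-2-enal
Conditions: SO3·pyridine, DMSO, i-Pr2NEt, CH2Cl2, −10 °C to 0 °C
Reagents that add atoms: none
Why: Parikh–Doering oxidation converts the primary allylic alcohol to the enal and the secondary alcohol to the methyl ketone in one operation, with an activated-sulfoxide oxidant that cannot oxidise the dithiane and a hindered amine too weak to scramble the alkene or C5.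

Step 13
Reactants: 18 (2E,5S)-5-[(tert-butyldimethylsilyl)oxy]-2-methyl-6-oxo-3-[(2-propyl-1,3-dithian-2-yl)methyl]hept-2-enal
Product: 19 (5S,6R)-5-[(tert-butyldimethylsilyl)oxy]-6-hydroxy-2,6-dimethyl-3-[(2-propyl-1,3-dithian-2-yl)methyl]cyclohex-2-en-1-one
Conditions: (5aR,10bS)-2-(pentafluorophenyl)-5a,10b-dihydro-4H,6H-indeno[2,1-b][1,2,4]triazolo[4,3-d][1,4]oxazin-2-ium tetrafluoroborate (15 mol%), i-Pr2NEt (15 mol%), toluene (0.02 M), 4 Å molecular sieves, rt to 40 °C
Reagents that add atoms: none
Why: Proposed new method: the carbene formed from the triazolium salt adds to the C1 aldehyde, proton transfer gives the dienaminol (Breslow intermediate), its C1 attacks the C6 ketone carbonyl, and proton transfer with loss of the carbene leaves the enone ketol, so the overall change is an isomerisation; the closest known reaction type is the enantioselective intramolecular crossed aldehyde–ketone benzoin reaction that gives six-membered tertiary ketols with aminoindanol triazolium catalysts, extended here to a tetrasubstituted enal as acyl anion donor. The cyclohexenone ring closes in a 6-exo-trig mode on the ketone carbonyl. The new C6 stereocentre is decided by which face of the ketone is attacked, and the C5 silyloxy group (Cornforth-type arrangement with the C5–O and C6=O dipoles opposed and pseudoaxial, methyl pseudoequatorial) together with the chiral catalyst should place the C6 hydroxyl trans to O5. The step needs acyl anion rather than homoenolate reactivity and needs C1 within reach of C6: electron-poor N-pentafluorophenyl triazolium carbenes are known to steer enals into acyl anion chemistry (as in their Stetter reactions), C3 is fully substituted and its attack on C6 would make a four-membered ring, and the alkene geometry from step 5 holds C1 cis to C4. A catalytic amount of a weak amine base and high dilution are meant to leave the C5 stereocentre next to the ketone and the silyloxy group intact and to suppress intermolecular benzoin coupling.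

Step 14
Reactants: 20 orsellinic acid
Product: 22 2,4-bis[(tert-butyldimethylsilyl)oxy]-6-methylbenzoic acid, via tris-silylated orsellinate 21 (not isolated)
Conditions: TBSCl (3.5 equiv), imidazole, DMF, rt; then AcOH/THF/H2O, rt
Reagents that add atoms: tert-butyldimethylsilyl chloride, CC(C)(C)[Si](C)(C)Cl
Why: Exhaustive silylation followed by selective hydrolysis of the far more labile silyl ester gives the free acid with both phenols masked by groups that fall in the last step together with the O5 silyl group.

Step 15
Reactants: 19 (5S,6R)-5-[(tert-butyldimethylsilyl)oxy]-6-hydroxy-2,6-dimethyl-3-[(2-propyl-1,3-dithian-2-yl)methyl]cyclohex-2-en-1-one; 22 2,4-bis[(tert-butyldimethylsilyl)oxy]-6-methylbenzoic acid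
Product: 24 the O6 2,4-bis[(tert-butyldimethylsilyl)oxy]-6-methylbenzoate of 19 (5S,6R), via mixed trifluoroacetic anhydride 23 (not isolated)
Conditions: 22 (3 equiv), (CF3CO)2O (3 equiv), CH2Cl2, 0 °C; then 19, 0 °C to rt
Reagents that add atoms: none
Why: Esterification through a mixed carboxylic–trifluoroacetic anhydride, in which the electron-rich, doubly ortho-substituted aroyl trifluoroacetate ionises to a linear acylium ion small enough to be captured by the hindered tertiary hydroxyl, the only free hydroxyl of 19.

Step 16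
Reactants: 24 the O6 2,4-bis[(tert-butyldimethylsilyl)oxy]-6-methylbenzoate of 19
Product: 25 tris-silylated talarophilone: (5S,6R)-5-[(tert-butyldimethylsilyl)oxy]-2,6-dimethyl-1-oxo-3-(2-oxopentyl)cyclohex-2-en-6-yl 2,4-bis[(tert-butyldimethylsilyl)oxy]-6-methylbenzoate
Conditions: MeI, CaCO3, MeCN/H2O (9:1), 45 °C
Reagents that add atoms: water, O
Why: Alkylative dithiane hydrolysis (S-methylation to a sulfonium ion, then attack of water) releases the side-chain ketone without an oxidant, so the electron-rich arene, the enone and the silyl ethers should survive.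

Step 17
Reactants: 25 tris-silylated talarophilone
Product: 26 talarophilone, (5S,6R)-5-hydroxy-2,6-dimethyl-1-oxo-3-(2-oxopentyl)cyclohex-2-en-6-yl 2,4-dihydroxy-6-methylbenzoate
Conditions: HF·pyridine, pyridine, THF, 0 °C to rt
Reagents that add atoms: none
Why: Fluoride-induced cleavage of the two aryl and one alkyl silicon–oxygen bonds in a buffered, non-basic medium should free all three hydroxyls without moving the hindered orsellinate to O5 or eliminating the C5 oxygen.

**Compound list**

1 | butanal | CCCC=O | starting material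
2 | 2-propyl-1,3-dithiane | CCCC1SCCCS1 | intermediate
3 | 4-chlorobut-2-yn-1-ol | OCC#CCCl | starting material
4 | 2-[(4-chlorobut-2-yn-1-yl)oxy]oxane (racemic acetal) | ClCC#CCOC1CCCCO1 | intermediate
5 | 2-lithio-2-propyl-1,3-dithiane (not isolated) | CCCC1([Li])SCCCS1 | intermediate
6 | 2-{[4-(2-propyl-1,3-dithian-2-yl)but-2-yn-1-yl]oxy}oxane | CCCC1(CC#CCOC2CCCCO2)SCCCS1 | intermediate
7 | 4-(2-propyl-1,3-dithian-2-yl)but-2-yn-1-ol | CCCC1(CC#CCO)SCCCS1 | intermediate
8 | alkenylmagnesium chelate, 4-methyl-3-[(2-propyl-1,3-dithian-2-yl)methyl]-2,5-dihydro-1,2-oxamagnesole (not isolated) | CCCC1(SCCCS1)CC2=C(C)CO[Mg]2 | intermediate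
9 | (2Z)-3-iodo-2-methyl-4-(2-propyl-1,3-dithian-2-yl)but-2-en-1-ol (I cis to CH2OH) | OC/C(C)=C(\I)CC1(CCC)SCCCS1 | intermediate
10 | 2-{[(2Z)-3-iodo-2-methyl-4-(2-propyl-1,3-dithian-2-yl)but-2-en-1-yl]oxy}oxane | CCCC1(SCCCS1)C/C(I)=C(\C)COC1CCCCO1 | intermediate
11 | racemic but-3-en-2-ol | CC(O)C=C | starting material
12 | (2R,3S)-3,4-epoxybutan-2-ol, i.e. (1R)-1-[(2S)-oxiran-2-yl]ethanol | C[C@@H](O)[C@@H]1CO1 | intermediate
13 | 2-{(1R)-1-[(2S)-oxiran-2-yl]ethoxy}oxane (acetal epimers) | C[C@@H](OC1CCCCO1)[C@@H]1CO1 | intermediate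
14 | alkenyllithium from 10, Li in place of I with geometry retained (not isolated) | CCCC1(SCCCS1)C/C([Li])=C(\C)COC1CCCCO1 | intermediate
15 | (2E,5S,6R)-2-methyl-1,6-bis(oxan-2-yloxy)-3-[(2-propyl-1,3-dithian-2-yl)methyl]hept-2-en-5-ol (C1 cis to C4) | CCCC1(SCCCS1)C/C(C[C@H](O)[C@@H](C)OC1CCCCO1)=C(\C)COC1CCCCO1 | intermediate
16 | C5 tert-butyldimethylsilyl ether of 15 | CCCC1(SCCCS1)C/C(C[C@H](O[Si](C)(C)C(C)(C)C)[C@@H](C)OC1CCCCO1)=C(\C)COC1CCCCO1 | intermediate
17 | (2E,5S,6R)-5-[(tert-butyldimethylsilyl)oxy]-2-methyl-3-[(2-propyl-1,3-dithian-2-yl)methyl]hept-2-ene-1,6-diol | CCCC1(SCCCS1)C/C(C[C@H](O[Si](C)(C)C(C)(C)C)[C@@H](C)O)=C(\C)CO | intermediate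
18 | (2E,5S)-5-[(tert-butyldimethylsilyl)oxy]-2-methyl-6-oxo-3-[(2-propyl-1,3-dithian-2-yl)methyl]hept-2-enal (CHO cis to C4) | O=C/C(C)=C(/CC1(CCC)SCCCS1)C[C@H](O[Si](C)(C)C(C)(C)C)C(C)=O | intermediate
19 | (5S,6R)-5-[(tert-butyldimethylsilyl)oxy]-6-hydroxy-2,6-dimethyl-3-[(2-propyl-1,3-dithian-2-yl)methyl]cyclohex-2-en-1-one (O5 and O6 trans) | CCCC1(SCCCS1)CC2=C(C)C(=O)[C@](C)(O)[C@@H](O[Si](C)(C)C(C)(C)C)C2 | intermediate
20 | orsellinic acid (2,4-dihydroxy-6-methylbenzoic acid) | Cc1cc(O)cc(O)c1C(=O)O | starting material
21 | tert-butyldimethylsilyl 2,4-bis[(tert-butyldimethylsilyl)oxy]-6-methylbenzoate (not isolated) | Cc1cc(O[Si](C)(C)C(C)(C)C)cc(O[Si](C)(C)C(C)(C)C)c1C(=O)O[Si](C)(C)C(C)(C)C | intermediate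
22 | 2,4-bis[(tert-butyldimethylsilyl)oxy]-6-methylbenzoic acid | Cc1cc(O[Si](C)(C)C(C)(C)C)cc(O[Si](C)(C)C(C)(C)C)c1C(=O)O | intermediate
23 | 2,4-bis[(tert-butyldimethylsilyl)oxy]-6-methylbenzoic trifluoroacetic anhydride (not isolated) | Cc1cc(O[Si](C)(C)C(C)(C)C)cc(O[Si](C)(C)C(C)(C)C)c1C(=O)OC(=O)C(F)(F)F | intermediate
24 | O6 2,4-bis[(tert-butyldimethylsilyl)oxy]-6-methylbenzoate of 19 (5S,6R) | CCCC1(SCCCS1)CC2=C(C)C(=O)[C@](C)(OC(=O)c3c(C)cc(O[Si](C)(C)C(C)(C)C)cc3O[Si](C)(C)C(C)(C)C)[C@@H](O[Si](C)(C)C(C)(C)C)C2 | intermediate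
25 | tris-silylated talarophilone (5S,6R), side-chain ketone free | CCCC(=O)CC1=C(C)C(=O)[C@](C)(OC(=O)c2c(C)cc(O[Si](C)(C)C(C)(C)C)cc2O[Si](C)(C)C(C)(C)C)[C@@H](O[Si](C)(C)C(C)(C)C)C1 | intermediate
26 | talarophilone (5S,6R) | CCCC(=O)CC1=C(C)C(=O)[C@](C)(OC(=O)c2c(C)cc(O)cc2O)[C@@H](O)C1 | target

**Count**

Total step count: 17. Longest linear sequence: 13 steps (3 to 26 through steps 2, 3, 4, 5, 6, 9, 10, 11, 12, 13, 15, 16, 17; the line from 1 is equally long).

**Steps most likely to fail**

Step 13. The hindered tetrasubstituted enal may add the carbene slowly, or the extended Breslow intermediate may be diverted by protonation at C3 into redox chemistry. Base may instead cause loss of silanol across C4–C5 or aldol closure of the C5 enolate onto the aldehyde. The ketone may also be attacked on the wrong face. The fallback keeps the C1–C6 bond but makes it by known reductive chemistry. It sets out from 18: SmI2 in THF with t-BuOH at −78 °C should couple the two carbonyls by ketyl pinacol cyclisation to the cis-1,6-diol F1. In such closures the new hydroxyl next to an oxygen-bearing carbon normally ends up trans to that oxygen, and samarium chelation makes the two new hydroxyls cis. Parikh–Doering oxidation of the secondary allylic hydroxyl of the diol, with the tertiary hydroxyl inert, then comes back to the route at 19.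

Step 15. The acylium ion may not be intercepted by the crowded tertiary hydroxyl, and trifluoroacetylation or acid-induced loss of the O5 silyl group followed by aroylation at O5 may take over. The fallback builds the arene on the oxygen instead of acylating with it. It sets out from 19.
- Commercial 2,2,6-trimethyl-4H-1,3-dioxin-4-one is C-acetylated through its lithium dienolate to the keto-dioxinone F2.
- The dianion of this is acetylated with N-methoxy-N-methylacetamide to the diketo-dioxinone F3.
- Heating F3 with 19 in toluene at 110 °C releases acetone and an acylketene, a sterically undemanding, neutral acylating agent that tertiary alcohols trap, to give the triketo ester F4.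
- Et3N in CH2Cl2 followed by mild acid should bring about aldol condensation and aromatisation to the free-phenol orsellinate F5.
- TBSCl and imidazole in DMF then come back to the route at 24.

Step 9. Iodine–lithium exchange may be incomplete or accompanied by attack of t-BuLi at sulfur, BF3 may be held by the two acetals and the dithiane, and the doubly flanked alkenyllithium may fail to open the epoxide. The fallback changes the metal, the electrophile and the oxidation level at which C6 enters. It sets out from 10.
- Iodine–magnesium exchange with i-PrMgCl·LiCl in THF, assisted by the cis allylic oxygen, gives the alkenylmagnesium chloride F6.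
- With catalytic CuI this opens commercial methyl (S)-glycidate at its CH2 to the α-hydroxy ester F7, with C5 already S.
- Silylation with TBSCl and imidazole gives the silyl ether ester F8.
- MeNHOMe·HCl with i-PrMgCl gives the Weinreb amide F9.
- MeMgBr gives the methyl ketone F10.
- Pyridinium p-toluenesulfonate in MeOH removes the acetal to give the hydroxy ketone F11.
- Parikh–Doering oxidation of the allylic alcohol comes back to the route at 18.

**Further compounds**

F1 | step 13 | cis-1,6-diol from pinacol closure of 18: 5-[(tert-butyldimethylsilyl)oxy]-2,6-dimethyl-3-[(2-propyl-1,3-dithian-2-yl)methyl]cyclohex-2-ene-1,6-diol, C6 hydroxyl trans to O5 and cis to the C1 hydroxyl | CCCC1(SCCCS1)CC2=C(C)[C@H](O)[C@](C)(O)[C@@H](O[Si](C)(C)C(C)(C)C)C2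
F2 | step 15 | 2,2-dimethyl-6-(2-oxopropyl)-4H-1,3-dioxin-4-one | CC(=O)CC1=CC(=O)OC(C)(C)O1
F3 | step 15 | 6-(2,4-dioxopentyl)-2,2-dimethyl-4H-1,3-dioxin-4-one | CC(=O)CC(=O)CC1=CC(=O)OC(C)(C)O1
F4 | step 15 | O6 3,5,7-trioxooctanoate of 19 | CCCC1(SCCCS1)CC2=C(C)C(=O)[C@](C)(OC(=O)CC(=O)CC(=O)CC(C)=O)[C@@H](O[Si](C)(C)C(C)(C)C)C2
F5 | step 15 | O6 2,4-dihydroxy-6-methylbenzoate of 19 | CCCC1(SCCCS1)CC2=C(C)C(=O)[C@](C)(OC(=O)c3c(C)cc(O)cc3O)[C@@H](O[Si](C)(C)C(C)(C)C)C2
F6 | step 9 | alkenylmagnesium chloride from 10, MgCl in place of I with geometry retained | CCCC1(SCCCS1)C/C([Mg]Cl)=C(\C)COC1CCCCO1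
F7 | step 9 | methyl (2S,4E)-2-hydroxy-5-methyl-6-(oxan-2-yloxy)-4-[(2-propyl-1,3-dithian-2-yl)methyl]hex-4-enoate | CCCC1(SCCCS1)C/C(C[C@H](O)C(=O)OC)=C(\C)COC1CCCCO1
F8 | step 9 | O2 tert-butyldimethylsilyl ether of F7 | CCCC1(SCCCS1)C/C(C[C@H](O[Si](C)(C)C(C)(C)C)C(=O)OC)=C(\C)COC1CCCCO1
F9 | step 9 | N-methoxy-N-methyl amide corresponding to F8 | CCCC1(SCCCS1)C/C(C[C@H](O[Si](C)(C)C(C)(C)C)C(=O)N(C)OC)=C(\C)COC1CCCCO1
F10 | step 9 | (3S,5E)-3-[(tert-butyldimethylsilyl)oxy]-6-methyl-7-(oxan-2-yloxy)-5-[(2-propyl-1,3-dithian-2-yl)methyl]hept-5-en-2-one | CCCC1(SCCCS1)C/C(C[C@H](O[Si](C)(C)C(C)(C)C)C(C)=O)=C(\C)COC1CCCCO1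
F11 | step 9 | (3S,5E)-3-[(tert-butyldimethylsilyl)oxy]-7-hydroxy-6-methyl-5-[(2-propyl-1,3-dithian-2-yl)methyl]hept-5-en-2-one | CCCC1(SCCCS1)C/C(C[C@H](O[Si](C)(C)C(C)(C)C)C(C)=O)=C(\C)CO
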